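Platanetin (3,5,7,8-tetrahydroxy-6-prenylflavone): route by ketene–siloxyalkyne benzannulation on a comenic acid-derived pyranone

**Plan**
1. The retrosynthesis first removes the C8–O bond (late hydroxylation) and the O-protecting groups. It then cuts ring A at C5–C6, C7–C8 and C4a–C5, and also at C8–C8a, the bond made by a 1,2-shift. This leaves a pyranonyl diazoketone and a prenyl siloxyalkyne.
2. Enabling feature: ring A sits on the C4a=C8a edge of the γ-pyranone (ring C) and carries C5–OH, C6–prenyl, C7–O and C8–H. A vinylketene plus ynol ether cascade writes exactly this ortho/meta order, so the 6- versus 8-prenyl question never arises.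
3. Forward: ring C is bought as comenic acid, with O1, C4=O and the 3-OH already in place. Ring B is attached at C2 by Suzuki coupling, the carboxyl group becomes the diazoketone, and ring A is closed last.
4. The siloxyalkyne is made from prenyl bromide and ethynylmagnesium bromide by acetylide oxidation and O-silylation.
5. After ring closure, C8 is the only C–H of ring A and lies para to the 5-OH. It is hydroxylated with persulfate, and acid then removes all groups.
6. Stereochemistry: the target has no stereocentre and no stereogenic double bond (the prenyl alkene carries two methyl groups). It is one achiral compound and nothing has to be set.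

Key step: step 7

Remark: flavone numbering (O1, C2 … C8a) is used for atoms of the target. Pyranone locants follow the name of the compound in question.

**Step 1**
Reactants: 1 comenic acid
Product: 2 6-bromo-5-hydroxy-4-oxo-4H-pyran-2-carboxylic acid
Conditions: Br2 (1.05 equiv), H2O, 0 °C → rt
Reagents that add atoms: bromine, BrBr
Why: Electrophilic bromination of a 3-hydroxy-4-pyranone goes to the free carbon next to the enolic hydroxyl (C6 of comenic acid), whereas C3 is deactivated by the flanking carboxyl and ketone groups.

**Step 2**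
Reactants: 2 6-bromo-5-hydroxy-4-oxo-4H-pyran-2-carboxylic acid
Product: 3 methoxymethyl 6-bromo-5-(methoxymethoxy)-4-oxo-4H-pyran-2-carboxylate
Conditions: MOMCl (2.4 equiv), i-Pr2NEt, CH2Cl2, 0 °C → rt
Reagents that add atoms: chloromethyl methyl ether, COCCl
Why: A double Williamson-type O-alkylation with the α-chloro ether masks the enol as a MOM ether and the acid as a MOM ester in one operation, and the β-bromo enone is inert to the hindered amine.

**Step 3**
Reactants: 3 methoxymethyl 6-bromo-5-(methoxymethoxy)-4-oxo-4H-pyran-2-carboxylate; 4 phenylboronic acid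
Product: 6 5-(methoxymethoxy)-4-oxo-6-phenyl-4H-pyran-2-carboxylic acid, via coupled MOM ester 5 (not isolated)
Conditions: Pd(dppf)Cl2 (3 mol %), K2CO3, 1,4-dioxane–H2O, 80 °C; then 1 M HCl, 0 °C, to pH 2–3, immediate extraction
Reagents that add atoms: water, O
Why: Suzuki–Miyaura coupling of 2-halo-3-alkoxy-4-pyranones is established because the C–Br bond of a β-bromo enone adds readily to Pd(0), and the activated acyloxymethyl ester is then saponified by the same aqueous carbonate while the MOM ether survives both the base and the brief cold acidification.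

**Step 4**
Reactants: 6 5-(methoxymethoxy)-4-oxo-6-phenyl-4H-pyran-2-carboxylic acid
Product: 8 6-(diazoacetyl)-3-(methoxymethoxy)-2-phenyl-4H-pyran-4-one, via mixed carbonic anhydride 7 (not isolated)
Conditions: i-BuOCOCl, N-methylmorpholine, THF, −20 °C; then CH2N2 (excess), Et2O, −20 → 0 °C
Reagents that add atoms: diazomethane, C=[N+]=[N-] (isobutyl chloroformate, CC(C)COC(=O)Cl, puts atoms only into 7)
Why: Arndt–Eistert-type acylation of diazomethane through the mixed anhydride avoids the HCl of acid chloride formation that would endanger the MOM ether, and chromone- and pyranone-2-carbonyl derivatives are known to give stable diazoketones in this way.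

**Step 5**
Reactants: 9 prenyl bromide; 10 ethynylmagnesium bromide
Product: 11 5-methylhex-4-en-1-yne
Conditions: CuCl (5 mol %), THF, 0 → 45 °C, 10 in excess; distillation
Reagents that add atoms: none
Why: Copper(I)-catalysed coupling of an alkynyl Grignard reagent with a primary allylic bromide gives the skipped enyne mainly by SN2 attack at the unhindered CH2 of the prenyl unit, and the excess of 10 suppresses double alkylation.

**Step 6**
Reactants: 11 5-methylhex-4-en-1-yne
Product: 14 triisopropyl(5-methylhex-4-en-1-ynyloxy)silane, via lithium acetylide 12 (not isolated), via lithium ynolate 13 (not isolated)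
Conditions: n-BuLi (1.0 equiv), THF, −78 °C; t-BuOOLi (t-BuOOH, LiHMDS), −78 → 0 °C; TIPSOTf, −78 → 0 °C
Reagents that add atoms: tert-butyl hydroperoxide (as lithium salt), CC(C)(C)OO; triisopropylsilyl triflate, CC(C)[Si](OS(=O)(=O)C(F)(F)F)(C(C)C)C(C)C (n-butyllithium, [Li]CCCC, puts lithium only into 12 and 13)
Why: Oxidation of a lithium acetylide with lithium tert-butyl peroxide followed by O-silylation is the standard entry to TIPS ynol ethers, since the nucleophilic peroxide leaves the prenyl alkene alone and the bulky silyl group goes to oxygen rather than carbon.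

**Step 7**
Reactants: 8 6-(diazoacetyl)-3-(methoxymethoxy)-2-phenyl-4H-pyran-4-one; 14 triisopropyl(5-methylhex-4-en-1-ynyloxy)silane
Product: 19 5-hydroxy-3-(methoxymethoxy)-6-(3-methylbut-2-enyl)-2-phenyl-7-(triisopropylsilyloxy)chromen-4-one, via pyranonylketene 15 (not isolated), via cyclobutenone 16 (not isolated), via dienylketene 17 (not isolated), via cyclohexadienone 18 (not isolated)
Conditions: 14 (1.5 equiv), ClCH2CH2Cl (degassed), hν (LED, 420–440 nm), rt; then 80 °C
Reagents that add atoms: none
Why: Proposed new method: irradiation expels N2 from 8 and the pyranone carbon C6 (flavone C8a) shifts to the diazo carbon (C8) in a Wolff rearrangement, giving ketene 15, whose electrophilic carbonyl carbon (C5) bonds to the nucleophilic prenyl-bearing carbon of 14 (C6) while C8 bonds to the siloxy carbon (C7) in a [2+2] cycloaddition that closes the transient four-membered ring of 16. At 80 °C 16 opens by a reversible 4π electrocyclic reaction to 17, and the isomer with the pyranone cis to the ketene closes ring A by a 6π electrocyclisation (C5 to C4a, the pyranone C5–H carbon), after which 18, a β-diketone in disguise, enolises irreversibly to the chelated C5 phenol. The closest known reaction type is the Danheiser benzannulation of vinyl, aryl and five-membered heteroaryl α-diazoketones with siloxyalkynes; a γ-pyranone has not yet carried the ketene, but its C5=C6 bond is only weakly aromatic and should act like the alkene of a vinyl diazoketone. No stereocentre is left, because the sp3 carbons of 16 and 18 are flattened on aromatisation. Regioselectivity comes from the polarisation of the ynol ether, and chemoselectivity from the much higher nucleophilicity of the siloxyalkyne compared with the trisubstituted prenyl alkene, whose one-carbon tether also forbids an intramolecular [2+2] reaction in 17. Light of 420–440 nm should reach only the weak n→π* band of the diazoketone, so that the 3-alkoxy-2-phenylpyranone and flavone chromophores are spared from hydrogen abstraction at the MOM group.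

**Step 8**
Reactants: 19 5-hydroxy-3-(methoxymethoxy)-6-(3-methylbut-2-enyl)-2-phenyl-7-(triisopropylsilyloxy)chromen-4-one
Product: 21 5-hydroxy-3,7-bis(methoxymethoxy)-6-(3-methylbut-2-enyl)-2-phenylchromen-4-one, via 7-phenol 20 (not isolated)
Conditions: TBAF (1.05 equiv), THF, 0 °C; then MOMCl (1.2 equiv), i-Pr2NEt (scavenger for adventitious HCl), 0 °C → rt
Reagents that add atoms: chloromethyl methyl ether, COCCl
Why: Fluoride desilylation frees the acidic 7-phenoxide, which undergoes Williamson-type etherification in the same flask while the 5-OH stays untouched because it is hydrogen-bonded to the C4 carbonyl, and the exchange is needed because an aryl TIPS ether would not survive the aqueous alkali of step 9.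

**Step 9**
Reactants: 21 5-hydroxy-3,7-bis(methoxymethoxy)-6-(3-methylbut-2-enyl)-2-phenylchromen-4-one
Product: 22 potassium 5-hydroxy-3,7-bis(methoxymethoxy)-6-(3-methylbut-2-enyl)-4-oxo-2-phenylchromen-8-yl sulfate
Conditions: K2S2O8 (1.2 equiv), aq KOH, pyridine, 0 °C → rt, dark, Ar; neutralise, wash with Et2O (recovers 21), extract into n-BuOH
Reagents that add atoms: potassium peroxodisulfate, [K+].[K+].[O-]S(=O)(=O)OOS(=O)(=O)[O-]
Why: In the Elbs persulfate oxidation the 5-phenoxide attacks the peroxide oxygen through its para carbon C8, the only free position of ring A, as in the classical 8-hydroxylation of 5-hydroxy-3,7-dialkoxyflavones, and the polar pathway in cold alkali in the dark should spare the prenyl alkene while the aryl sulfate shields the new oxygen from over-oxidation.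

**Step 10**
Reactants: 22 potassium 5-hydroxy-3,7-bis(methoxymethoxy)-6-(3-methylbut-2-enyl)-4-oxo-2-phenylchromen-8-yl sulfate
Product: 23 platanetin
Conditions: 2 M HCl, MeOH–H2O, 50 °C, Ar
Reagents that add atoms: none
Why: Acid-catalysed solvolysis of the aryl sulfate (S–O cleavage) and acetal cleavage of both MOM ethers proceed under the dilute HCl/MeOH conditions commonly used for prenylated flavonoids, which are mild enough to limit chroman formation from the ortho-prenylphenol, and exclusion of air protects the 5,8-hydroquinone.

**Compound list**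
1 | comenic acid (5-hydroxy-4-oxo-4H-pyran-2-carboxylic acid) | O=C(O)c1cc(=O)c(O)co1 | starting material
2 | 6-bromo-5-hydroxy-4-oxo-4H-pyran-2-carboxylic acid | O=C(O)c1cc(=O)c(O)c(Br)o1 | intermediate
3 | methoxymethyl 6-bromo-5-(methoxymethoxy)-4-oxo-4H-pyran-2-carboxylate | COCOC(=O)c1cc(=O)c(OCOC)c(Br)o1 | intermediate
4 | phenylboronic acid | OB(O)c1ccccc1 | starting material
5 | methoxymethyl 5-(methoxymethoxy)-4-oxo-6-phenyl-4H-pyran-2-carboxylate | COCOC(=O)c1cc(=O)c(OCOC)c(-c2ccccc2)o1 | intermediate
6 | 5-(methoxymethoxy)-4-oxo-6-phenyl-4H-pyran-2-carboxylic acid | O=C(O)c1cc(=O)c(OCOC)c(-c2ccccc2)o1 | intermediate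
7 | isobutyl carbonic anhydride of 6 | CC(C)COC(=O)OC(=O)c1cc(=O)c(OCOC)c(-c2ccccc2)o1 | intermediate
8 | 6-(diazoacetyl)-3-(methoxymethoxy)-2-phenyl-4H-pyran-4-one | [N-]=[N+]=CC(=O)c1cc(=O)c(OCOC)c(-c2ccccc2)o1 | intermediate
9 | prenyl bromide (1-bromo-3-methylbut-2-ene) | CC(C)=CCBr | starting material
10 | ethynylmagnesium bromide | C#C[Mg]Br | starting material
11 | 5-methylhex-4-en-1-yne | C#CCC=C(C)C | intermediate
12 | lithium 5-methylhex-4-en-1-ynide | [Li]C#CCC=C(C)C | intermediate
13 | lithium 5-methylhex-4-en-1-yn-1-olate | [Li+].[O-]C#CCC=C(C)C | intermediate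
14 | triisopropyl(5-methylhex-4-en-1-ynyloxy)silane | CC(C)=CCC#CO[Si](C(C)C)(C(C)C)C(C)C | intermediate
15 | [5-(methoxymethoxy)-4-oxo-6-phenyl-4H-pyran-2-yl]ketene | O=C=Cc1cc(=O)c(OCOC)c(-c2ccccc2)o1 | intermediate
16 | 4-[5-(methoxymethoxy)-4-oxo-6-phenylpyran-2-yl]-2-(3-methylbut-2-enyl)-3-(triisopropylsilyloxy)cyclobut-2-enone (racemic) | CC(C)=CCC1=C(O[Si](C(C)C)(C(C)C)C(C)C)C(c2cc(=O)c(OCOC)c(-c3ccccc3)o2)C1=O | intermediate
17 | dienylketene with the pyranone cis to the ketene-bearing carbon | CC(C)=CCC(=C=O)/C(O[Si](C(C)C)(C(C)C)C(C)C)=C\c1cc(=O)c(OCOC)c(-c2ccccc2)o1 | intermediate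
18 | 4a-H cyclohexadienone tautomer of 19 (racemic) | CC(C)=CCC1=C(O[Si](C(C)C)(C(C)C)C(C)C)C=C2OC(c3ccccc3)=C(OCOC)C(=O)C2C1=O | intermediate
19 | 5-hydroxy-3-(methoxymethoxy)-6-(3-methylbut-2-enyl)-2-phenyl-7-(triisopropylsilyloxy)chromen-4-one | CC(C)=CCc1c(O[Si](C(C)C)(C(C)C)C(C)C)cc2oc(-c3ccccc3)c(OCOC)c(=O)c2c1O | intermediate
20 | 5,7-dihydroxy-3-(methoxymethoxy)-6-(3-methylbut-2-enyl)-2-phenylchromen-4-one | CC(C)=CCc1c(O)cc2oc(-c3ccccc3)c(OCOC)c(=O)c2c1O | intermediate
21 | 5-hydroxy-3,7-bis(methoxymethoxy)-6-(3-methylbut-2-enyl)-2-phenylchromen-4-one | CC(C)=CCc1c(OCOC)cc2oc(-c3ccccc3)c(OCOC)c(=O)c2c1O | intermediate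
22 | potassium 5-hydroxy-3,7-bis(methoxymethoxy)-6-(3-methylbut-2-enyl)-4-oxo-2-phenylchromen-8-yl sulfate | CC(C)=CCc1c(OCOC)c(OS(=O)(=O)[O-])c2oc(-c3ccccc3)c(OCOC)c(=O)c2c1O.[K+] | intermediate
23 | platanetin (3,5,7,8-tetrahydroxy-6-(3-methylbut-2-enyl)-2-phenylchromen-4-one, achiral) | CC(C)=CCc1c(O)c(O)c2oc(-c3ccccc3)c(O)c(=O)c2c1O | target

**Step count**
Total step count: 10.
Longest linear sequence: 8 (steps 1–4 and 7–10).

**Steps most likely to fail**

**Step 7.**
- The light may degrade the pyranone chromophore.
- The ketene may dimerise, or be trapped by the product phenol, faster than it meets the alkyne.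
- The 6π closure onto a carbon that already bears the C4 acyl group may lag behind re-closure to the cyclobutenone.

The fallback uses only known chemistry and buys ring A instead of building it. It sets out from prenyl bromide 9 and comes back at 21. Treatment of 9 with Bu3SnLi (THF, −78 °C) gives tributyl(3-methylbut-2-enyl)stannane F1. Purchased galangin F2 is alkylated with MOMCl (2.2 equiv) and i-Pr2NEt at O3 and O7 only, the chelated 5-OH staying free, to give 5-hydroxy-3,7-bis(methoxymethoxy)-2-phenylchromen-4-one F3. Iodination ortho to the free 5-OH with BnMe3N·ICl2 and CaCO3 in CH2Cl2–MeOH gives 5-hydroxy-6-iodo-3,7-bis(methoxymethoxy)-2-phenylchromen-4-one F4. Stille coupling of F4 with F1 (Pd(PPh3)4, DMF, 90 °C) gives 21. The price is that 6- versus 8-selectivity then depends on the iodination.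

**Step 9.**
- Conversion may stay low because the chelated, lipophilic phenol is hard to ionise and dissolve.
- Radical decomposition of persulfate may attack the prenyl alkene.

The fallback sets out from 20, which is now isolated after the TBAF stage of step 8, and comes back at 23. Magnesium-mediated ortho-formylation (Casnati–Skattebøl; MgCl2, Et3N, paraformaldehyde, MeCN, reflux) can only strike C8 and gives 5,7-dihydroxy-3-(methoxymethoxy)-6-(3-methylbut-2-enyl)-4-oxo-2-phenylchromene-8-carbaldehyde F5. Dakin oxidation (H2O2, aq NaOH, THF, 0 °C, Ar, Na2S2O4 quench) gives 5,7,8-trihydroxy-3-(methoxymethoxy)-6-(3-methylbut-2-enyl)-2-phenylchromen-4-one F6. The conditions of step 10 convert F6 into 23.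

**Step 6.**
- Base may isomerise the skipped enyne to conjugated isomers.
- Oxygen transfer to the acetylide may be incomplete.
- Silylation may occur at carbon.

The fallback reaches the ynolate by ester homologation instead of acetylide oxidation. It sets out from 9 and comes back at 13. Palladium-catalysed ethoxycarbonylation of 9 (CO, EtOH, PdCl2(PPh3)2, K2CO3) gives ethyl 4-methylpent-3-enoate F7, which is also sold. In the Kowalski homologation, LiCHBr2 (CH2Br2, LiTMP, THF, −78 °C) converts F7 into lithium 1,1-dibromo-5-methylhexa-1,4-dien-2-olate F8. Bromine–lithium exchange with n-BuLi and warming trigger the 1,2-shift of the prenyl group to give 13, which is silylated as in step 6 to 14.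

**Further compounds**
F1 | step 7 | tributyl(3-methylbut-2-enyl)stannane | CCCC[Sn](CCCC)(CCCC)CC=C(C)C
F2 | step 7 | galangin (3,5,7-trihydroxyflavone, purchased) | O=c1c(O)c(-c2ccccc2)oc2cc(O)cc(O)c12
F3 | step 7 | 5-hydroxy-3,7-bis(methoxymethoxy)-2-phenylchromen-4-one | COCOc1cc(O)c2c(=O)c(OCOC)c(-c3ccccc3)oc2c1
F4 | step 7 | 5-hydroxy-6-iodo-3,7-bis(methoxymethoxy)-2-phenylchromen-4-one | COCOc1cc2oc(-c3ccccc3)c(OCOC)c(=O)c2c(O)c1I
F5 | step 9 | 5,7-dihydroxy-3-(methoxymethoxy)-6-(3-methylbut-2-enyl)-4-oxo-2-phenylchromene-8-carbaldehyde | CC(C)=CCc1c(O)c(C=O)c2oc(-c3ccccc3)c(OCOC)c(=O)c2c1O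
F6 | step 9 | 5,7,8-trihydroxy-3-(methoxymethoxy)-6-(3-methylbut-2-enyl)-2-phenylchromen-4-one | CC(C)=CCc1c(O)c(O)c2oc(-c3ccccc3)c(OCOC)c(=O)c2c1O
F7 | step 6 | ethyl 4-methylpent-3-enoate | CCOC(=O)CC=C(C)C
F8 | step 6 | lithium 1,1-dibromo-5-methylhexa-1,4-dien-2-olate | CC(C)=CCC([O-])=C(Br)Br.[Li+]
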